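**Retrosynthetic overview**
- The target is (+)-catechin-(4α→8)-(−)-epicatechin-(4β→6)-(+)-catechin. Both interflavan C4–aryl bonds are cut (Friedel–Crafts retrons); rings A, B and C of all three units come ready-made from (+)-catechin 1, (−)-epicatechin 2 and (+)-taxifolin 3.
- Lower bond (4β→6): the C4 cation of benzyl-protected epicatechin is joined to benzyl-protected catechin whose C8 carries a bromine cap, so only C6 can react.
- Upper bond (4α→8): the top unit is armed without benzyl groups. Taxifolin is reduced and, in the same operation, two boron rings close at once (a catechol dioxaborole and a peri O4–B–O5 dioxaborinine). The six-membered ring is a latent o-quinone methide that alkylates C8 of the middle unit anti to the 3-OH.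
- Ring order: no skeletal ring is built. The only rings formed are the two boracycles (together in step 6, opened again in step 7); one hydrogenolysis then removes eight benzyl groups and the bromine.

Assumption: where a C4–O group is only a leaving group (the 4-ether and the flavan-3,4-diol derivatives), its configuration is immaterial and it is drawn as the expected major epimer.

**Route**

Step 1
Reactants: 1 (+)-catechin
Product: 4 5,7,3',4'-tetra-O-benzyl-(+)-catechin
Conditions: BnBr (4.4 equiv), K2CO3 (5 equiv), DMF, 0 °C → rt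
Reagents that add atoms: benzyl bromide, BrCc1ccccc1
Why: Williamson etherification in which K2CO3 deprotonates only the four phenols, so the secondary 3-OH stays free and no stereocentre is touched.

Step 2
Reactants: 4 5,7,3',4'-tetra-O-benzyl-(+)-catechin
Product: 5 8-bromo-5,7,3',4'-tetra-O-benzyl-(+)-catechin
Conditions: NBS (1.0 equiv), CH2Cl2, −20 °C
Reagents that add atoms: N-bromosuccinimide, O=C1CCC(=O)N1Br
Why: Electrophilic aromatic bromination that goes selectively to C8 of ring A in the benzyl ether (C6 is flanked by two OBn groups), installing a removable cap that leaves C6 as the only free position of this ring.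

Step 3
Reactants: 2 (−)-epicatechin
Product: 6 5,7,3',4'-tetra-O-benzyl-(−)-epicatechin
Conditions: BnBr (4.4 equiv), K2CO3 (5 equiv), DMF, 0 °C → rt
Reagents that add atoms: benzyl bromide, BrCc1ccccc1
Why: Williamson etherification of the four phenols only, leaving the axial 3-OH free and both stereocentres untouched.

Step 4
Reactants: 6 5,7,3',4'-tetra-O-benzyl-(−)-epicatechin
Product: 7 4β-(2-ethoxyethoxy)-5,7,3',4'-tetra-O-benzyl-(−)-epicatechin
Conditions: DDQ (2 equiv), 2-ethoxyethanol (5 equiv), CH2Cl2, rt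
Reagents that add atoms: 2-ethoxyethanol, CCOCCO
Why: DDQ benzylic oxidation (hydride abstraction at C4, the cation being stabilised by the three oxygens of ring A) followed by capture by the alcohol anti to the axial 3-OH, giving the 4β (3,4-trans) ether whose C4 centre is re-formed in step 5.

Step 5
Reactants: 7 4β-(2-ethoxyethoxy)-5,7,3',4'-tetra-O-benzyl-(−)-epicatechin; 5 8-bromo-5,7,3',4'-tetra-O-benzyl-(+)-catechin
Product: 8 5,7,3',4'-tetra-O-benzylepicatechin-(4β→6)-(8-bromo-5,7,3',4'-tetra-O-benzylcatechin)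
Conditions: 5 (4 equiv, excess recovered), Me3SiOSO2CF3 (0.2 equiv), CH2Cl2, −78 → −40 °C
Reagents that add atoms: none
Why: Lewis-acid-catalysed Friedel–Crafts interflavan coupling in which the C4 cation of 7 is attacked by C6 of 5 (C8 is bromine-capped) from the β face, anti to the axial 3-OH, setting C4 of the middle unit as 4β (3,4-trans), while the excess of 5 outcompetes self-condensation of 7 through its own C8.

Step 6
Reactants: 3 (+)-taxifolin
Product: 10 leucocyanidin 3',4'-O:4,5-O-bis(phenylboronate), via 2,3-trans-3,4-trans-leucocyanidin 9 (not isolated)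
Conditions: NaBH4 (4 equiv), EtOH/THF, 0 °C; AcOH to pH 6, MeOH co-evaporation (×3); then PhB(OH)2 (2.1 equiv), 4 Å molecular sieves, THF, rt, same flask
Reagents that add atoms: phenylboronic acid, OB(O)c1ccccc1
Why: NaBH4 ketone reduction (axial hydride delivery gives the equatorial 4α-OH of diol 9) followed by twofold boronic ester condensation that closes two rings in one operation, the five-membered catechol dioxaborole and the six-membered peri O4–B–O5 dioxaborinine (a Nagata-type 4H-1,3,2-benzodioxaborinine), with no final stereocentre set here because C4 is re-formed in step 7.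

Step 7
Reactants: 10 leucocyanidin 3',4'-O:4,5-O-bis(phenylboronate); 8 5,7,3',4'-tetra-O-benzylepicatechin-(4β→6)-(8-bromo-5,7,3',4'-tetra-O-benzylcatechin)
Product: 12 catechin-(4α→8)-(5,7,3',4'-tetra-O-benzylepicatechin)-(4β→6)-(8-bromo-5,7,3',4'-tetra-O-benzylcatechin), via boron-bound trimer 11 (not isolated)
Conditions: 8 (1.5 equiv), BF3·OEt2 (0.2 equiv), CH2Cl2/THF 5:1, −40 → 0 °C, 10 added slowly; then MeOH/H2O
Reagents that add atoms: none
Why: Proposed new method: catalytic BF3·OEt2 opens the C4–O bond of the benzodioxaborinine to the O5-borylated o-quinone methide (C4 cation), by analogy with Lewis-acid unmasking of 2-phenyl-4H-1,3,2-benzodioxaborinines and with the classical flavan-3,4-diol/flavan-3-ol condensation, and C8 of the upper unit of 8 (C8 of the lower unit is brominated, its C6 is substituted, and C6 of the upper unit is flanked by two OBn groups) adds in a Friedel–Crafts step anti to the equatorial 3-OH to set the 4α (3,4-trans) bond, after which aqueous methanol hydrolyses both boron esters.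

Step 8
Reactants: 12 catechin-(4α→8)-(5,7,3',4'-tetra-O-benzylepicatechin)-(4β→6)-(8-bromo-5,7,3',4'-tetra-O-benzylcatechin)
Product: 13 catechin-(4α→8)-epicatechin-(4β→6)-catechin
Conditions: H2 (1 atm), Pd(OH)2/C (20 wt%), Et3N (1.5 equiv), THF/MeOH/H2O 20:1:1, rt
Reagents that add atoms: none
Why: Catalytic hydrogenolysis over Pd(OH)2/C cleaves the eight benzyl ethers and the aryl C–Br bond in one operation while Et3N traps HBr, so the acid-labile interflavan bonds and all eight stereocentres are untouched.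

**Compound list**

1 | (+)-catechin, (2R,3S)-2-(3,4-dihydroxyphenyl)chromane-3,5,7-triol | Oc1cc(O)c2c(c1)O[C@H](c1ccc(O)c(O)c1)[C@@H](O)C2 | starting material
2 | (−)-epicatechin, (2R,3R)-2-(3,4-dihydroxyphenyl)chromane-3,5,7-triol | Oc1cc(O)c2c(c1)O[C@H](c1ccc(O)c(O)c1)[C@H](O)C2 | starting material
3 | (+)-taxifolin, (2R,3R)-2-(3,4-dihydroxyphenyl)-3,5,7-trihydroxychroman-4-one | Oc1cc(O)c2c(c1)O[C@H](c1ccc(O)c(O)c1)[C@@H](O)C2=O | starting material
4 | 5,7,3',4'-tetra-O-benzyl-(+)-catechin (3-OH free) | c3ccccc3COc1cc(OCc3ccccc3)c2c(c1)O[C@H](c1ccc(OCc3ccccc3)c(OCc3ccccc3)c1)[C@@H](O)C2 | intermediate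
5 | 8-bromo-5,7,3',4'-tetra-O-benzyl-(+)-catechin | c3ccccc3COc1cc(OCc3ccccc3)c2c(c1Br)O[C@H](c1ccc(OCc3ccccc3)c(OCc3ccccc3)c1)[C@@H](O)C2 | intermediate
6 | 5,7,3',4'-tetra-O-benzyl-(−)-epicatechin (3-OH free) | c3ccccc3COc1cc(OCc3ccccc3)c2c(c1)O[C@H](c1ccc(OCc3ccccc3)c(OCc3ccccc3)c1)[C@H](O)C2 | intermediate
7 | 4β-(2-ethoxyethoxy)-5,7,3',4'-tetra-O-benzyl-(−)-epicatechin (2α-aryl, 3α-OH, 4β-OR) | c3ccccc3COc1cc(OCc3ccccc3)c2c(c1)O[C@H](c1ccc(OCc3ccccc3)c(OCc3ccccc3)c1)[C@H](O)[C@H]2OCCOCC | intermediate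
8 | 5,7,3',4'-tetra-O-benzylepicatechin-(4β→6)-(8-bromo-5,7,3',4'-tetra-O-benzylcatechin) | c3ccccc3COc1cc(OCc3ccccc3)c2c(c1)O[C@H](c1ccc(OCc3ccccc3)c(OCc3ccccc3)c1)[C@H](O)[C@H]2c1c(OCc3ccccc3)c(Br)c2c(c1OCc3ccccc3)C[C@H](O)[C@@H](c1ccc(OCc3ccccc3)c(OCc3ccccc3)c1)O2 | intermediate
9 | 2,3-trans-3,4-trans-leucocyanidin, (2R,3S,4R)-2-(3,4-dihydroxyphenyl)chromane-3,4,5,7-tetraol | Oc1cc(O)c2c(c1)O[C@H](c1ccc(O)c(O)c1)[C@@H](O)[C@@H]2O | intermediate (not isolated)
10 | leucocyanidin bis(phenylboronate): ring B catechol closed to a 2-phenyl-1,3,2-benzodioxaborole, O4 and O5 bridged by B–Ph as a peri-fused dioxaborinine, 3-OH and 7-OH free (2α-aryl, 3β-OH, 4α-O) | Oc1cc(O3)c2c(c1)O[C@H](c1ccc4OB(c5ccccc5)Oc4c1)[C@@H](O)[C@@H]2OB3c1ccccc1 | intermediate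
11 | boron-bound trimer: as 12, but the top unit carries the catechol phenylboronate and O5–B(OH)Ph | Oc1cc(OB(O)c3ccccc3)c2c(c1)O[C@H](c1ccc4OB(c5ccccc5)Oc4c1)[C@@H](O)[C@@H]2c1c(OCc3ccccc3)cc(OCc3ccccc3)c2c1O[C@H](c1ccc(OCc3ccccc3)c(OCc3ccccc3)c1)[C@H](O)[C@H]2c1c(OCc3ccccc3)c(Br)c2c(c1OCc3ccccc3)C[C@H](O)[C@@H](c1ccc(OCc3ccccc3)c(OCc3ccccc3)c1)O2 | intermediate (not isolated)
12 | catechin-(4α→8)-(5,7,3',4'-tetra-O-benzylepicatechin)-(4β→6)-(8-bromo-5,7,3',4'-tetra-O-benzylcatechin) | Oc1cc(O)c2c(c1)O[C@H](c1ccc(O)c(O)c1)[C@@H](O)[C@@H]2c1c(OCc3ccccc3)cc(OCc3ccccc3)c2c1O[C@H](c1ccc(OCc3ccccc3)c(OCc3ccccc3)c1)[C@H](O)[C@H]2c1c(OCc3ccccc3)c(Br)c2c(c1OCc3ccccc3)C[C@H](O)[C@@H](c1ccc(OCc3ccccc3)c(OCc3ccccc3)c1)O2 | intermediate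
13 | catechin-(4α→8)-epicatechin-(4β→6)-catechin (CNP0178679.1) | Oc1cc(O)c2c(c1)O[C@H](c1ccc(O)c(O)c1)[C@@H](O)[C@@H]2c1c(O)cc(O)c2c1O[C@H](c1ccc(O)c(O)c1)[C@H](O)[C@H]2c1c(O)cc2c(c1O)C[C@H](O)[C@@H](c1ccc(O)c(O)c1)O2 | target

**Step count**
Total: 8 steps. Longest linear sequence: 5 steps (1 → 4 → 5 → 8 → 12 → 13, or 2 → 6 → 7 → 8 → 12 → 13).

**Steps most likely to fail**

Step 7 (boron-mediated upper coupling). The unprotected ring A of the top unit can be alkylated again, or the boracycle may not ionise cleanly. The fallback leaves the boron route and sets out from 5 and 8. DDQ/2-ethoxyethanol oxidation of 5 gives the bromine-capped, fully benzylated electrophile 8-bromo-4β-(2-ethoxyethoxy)-5,7,3',4'-tetra-O-benzylcatechin F1. Coupling of F1 with 8 (Me3SiOSO2CF3, CH2Cl2, −78 °C) gives the fully protected trimer (8-bromo-5,7,3',4'-tetra-O-benzylcatechin)-(4α→8)-(5,7,3',4'-tetra-O-benzylepicatechin)-(4β→6)-(8-bromo-5,7,3',4'-tetra-O-benzylcatechin) F2, whose capped top ring cannot self-condense. Hydrogenolysis of F2 under the conditions of step 8 (twelve benzyl ethers, two bromides) comes back to the route at 13.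

Step 6 (reduction and double boracycle closure). Diol 9 may oligomerise during the solvent switch, or the peri dioxaborinine may not close.

Step 5 (4β→6 coupling at the hindered C6). Electrophile 7 can self-condense through its own free C8 faster than it is trapped by 5. The fallback gives the middle unit its own orthogonal cap and sets out from 6. NIS (CH2Cl2, −20 °C) gives 8-iodo-5,7,3',4'-tetra-O-benzylepicatechin F3. DDQ/2-ethoxyethanol gives 8-iodo-4β-(2-ethoxyethoxy)-5,7,3',4'-tetra-O-benzylepicatechin F4. Coupling of F4 with 5 (1.2 equiv, Me3SiOSO2CF3, CH2Cl2, −78 °C) gives the doubly capped dimer (8-iodo-5,7,3',4'-tetra-O-benzylepicatechin)-(4β→6)-(8-bromo-5,7,3',4'-tetra-O-benzylcatechin) F5. Treatment with iPrMgCl·LiCl (4 equiv, THF, −30 °C; iodine–magnesium exchange is much faster than bromine–magnesium exchange) and a MeOH quench removes only the iodine and comes back to the route at 8.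

**Further compounds**
F1 | step 7 | 8-bromo-4β-(2-ethoxyethoxy)-5,7,3',4'-tetra-O-benzylcatechin | c3ccccc3COc1cc(OCc3ccccc3)c2c(c1Br)O[C@H](c1ccc(OCc3ccccc3)c(OCc3ccccc3)c1)[C@@H](O)[C@H]2OCCOCC
F2 | step 7 | (8-bromo-5,7,3',4'-tetra-O-benzylcatechin)-(4α→8)-(5,7,3',4'-tetra-O-benzylepicatechin)-(4β→6)-(8-bromo-5,7,3',4'-tetra-O-benzylcatechin) | c3ccccc3COc1cc(OCc3ccccc3)c2c(c1Br)O[C@H](c1ccc(OCc3ccccc3)c(OCc3ccccc3)c1)[C@@H](O)[C@@H]2c1c(OCc3ccccc3)cc(OCc3ccccc3)c2c1O[C@H](c1ccc(OCc3ccccc3)c(OCc3ccccc3)c1)[C@H](O)[C@H]2c1c(OCc3ccccc3)c(Br)c2c(c1OCc3ccccc3)C[C@H](O)[C@@H](c1ccc(OCc3ccccc3)c(OCc3ccccc3)c1)O2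
F3 | step 5 | 8-iodo-5,7,3',4'-tetra-O-benzylepicatechin | c3ccccc3COc1cc(OCc3ccccc3)c2c(c1I)O[C@H](c1ccc(OCc3ccccc3)c(OCc3ccccc3)c1)[C@H](O)C2
F4 | step 5 | 8-iodo-4β-(2-ethoxyethoxy)-5,7,3',4'-tetra-O-benzylepicatechin | c3ccccc3COc1cc(OCc3ccccc3)c2c(c1I)O[C@H](c1ccc(OCc3ccccc3)c(OCc3ccccc3)c1)[C@H](O)[C@H]2OCCOCC
F5 | step 5 | (8-iodo-5,7,3',4'-tetra-O-benzylepicatechin)-(4β→6)-(8-bromo-5,7,3',4'-tetra-O-benzylcatechin) | c3ccccc3COc1cc(OCc3ccccc3)c2c(c1I)O[C@H](c1ccc(OCc3ccccc3)c(OCc3ccccc3)c1)[C@H](O)[C@H]2c1c(OCc3ccccc3)c(Br)c2c(c1OCc3ccccc3)C[C@H](O)[C@@H](c1ccc(OCc3ccccc3)c(OCc3ccccc3)c1)O2
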